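If we follow one substrate molecule as it leaves, it either becomes target or goes somewhere unseen, and a target molecule later decays, so the peak stands where inflow equals outflow. The noon run is this very flask.

| flask | substrate | coupling partner | remark | time |
|---|---|---|---|---|
| noon | 19 mM | 38 mM | the very flask that is asked about, followed so far |  |
| spring | 13 mM | 38 mM | run made earlier |  |
| flask | 19 mM | 38.0 mM |  | 3.0 d |
- noon (time / h: target / %, substrate / %): 0.500: 6.1, 91.6; 1.00: 8.5, 84.8; 2.00: 10.6, 80.1; 4.00: 10.0, 73.0; 10.0: 4.1, 66.9; 20.0: 1.7, 63.1; 40.0: 0.1, 61.6
- spring (time / d: target / %, substrate / %): 0.0278: 6.8, 89.0; 0.0625: 10.1, 82.9; 0.125: 11.4, 74.8; 0.333: 5.6, 67.7; 0.625: 1.7, 63.3; 1.25: 1.3, 59.6; 3.00: 0.1, 55.4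

(each reading ± 0.5 percentage points)

* the moment within 3.0 d at which there is most target
* the amount of target, in percent of the substrate charged, at that time

1. Call the target's share (the selectivity) the fraction of departing substrate that becomes target. The first readings give 0.726 at noon and 0.618 in spring, with the same partner charge. These are separate flasks with different substrate charges, and each reading scatters by 0.5 percentage points; we take the mean share 0.672.

2. The first way to target's decay rate is the noon tail, from 4.00 h to 10.0 h: 0.149 /h.

3. The second way is a balance over the same window. Target fell by 5.9 points, yet by our share we reckon that substrate fed in 4.1 points. Scaling the tail rate by the gross loss gives 0.252 /h. The two ways part, with the second faster, and the tail is the one that cheats, because it sees the net fall, which is smaller than the gross loss.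

4. At 2.00 h, we reckon the outflow at 2.67 %/h. Our reckoned inflow is 3.16 %/h before that reading, which is more, and 2.39 %/h after it, which is less. So we expect the peak near 0.0833 d, with height 10.5%.

The forecast gives 0.11 d and 10.9%: “Target peaks early and then decays”.

The flask gives 10.3% at 0.0923 d.

    substrate + coupling partner → target (k = 0.00130 /M/s)
    substrate + 2 coupling partner → side product (k = 0.0200 /M²/s)
    2 coupling partner → self-condensation product (k = 0.00420 /M/s)
    target → over-reaction product (k = 9.10 × 10⁻⁵ /s)

The steps give the flask a share of 0.631 at the start, against our 0.672 from the first readings. Counting over-reaction product as target that has passed on, the flask at 3.00 d has lost 39.8% of its substrate, and its share by then is 0.847. The neighbouring flask with 150 mM of coupling partner reaches 15.5% of target. By 3.00 d it has lost 63.8% of its substrate, its share is 0.620, and side product stands at 24.2%.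

Readings and results come from a simulation from invented constants.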